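## Structural features

Hansforester J is a linear oligoester of four units: ring A, a 5-substituted resorcinol with an (R)-2-oxypropyl chain; unit B, an (R)-3-oxybutanoyl group; ring C, a 2,4-dihydroxybenzoate with an (R)-2-oxypropyl chain at C6; and unit D, an (R)-3-hydroxybutanoyl group carrying the only free alcohol. Three ester bonds join them: ring A carbinol oxygen to the unit B carbonyl, unit B C3 oxygen to the ring C carboxyl, and ring C side-chain oxygen to the unit D carbonyl. The four stereocentres are isolated methyl carbinols, all (R), each at least three atoms from the next, so none can control another and each must be imported or set by a catalyst. Two features are fragile under base: the 3-acyloxybutanoate esters, which can lose carboxylate by E1cB elimination, and the free resorcinols, which also tolerate no oxidants. The ring C side-chain oxygen, when free, sits where it can attack the C1 ester and close a dihydroisocoumarin. The real difficulty is ring C: its carboxyl is flanked by the C2 oxygen and the C6 chain, so its ester with a secondary alcohol cannot be made by ordinary acylation, and C1, C2, C4 and C6 must be set without regiochemical ambiguity. The key step uses the mapping of ring C atoms C1 (carboxyl), C2 (oxygen), C3 and C6 (chain) onto C5, C4, C3 and C6 of a 2-pyrone-5-carboxylate, with C4 (oxygen) and C5 coming from the two carbons of a ketene acetal. The para relation of carboxyl and C4 oxygen is the innate regiochemistry of that pairing.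

## Logic of the disconnections

30 ⇒ 29 ⇒ 28. The four aryl O–benzyl bonds and then the O–Si bond on unit D are restored. All sensitive features of 30 are thereby unveiled last, under neutral hydrogenolysis and mildly acidic fluoride. The gain is that every earlier intermediate is non-polar and robust. The demand is that no ester is benzylic (all ester oxygens sit on homobenzylic or aliphatic carbons) and that desilylation is never basic.

28 ⇒ 27 + 3. The acyl C–O bond between the unit D carbonyl and the ring C side-chain oxygen is cut. It is an unhindered ester, and 3 is needed anyway for ring C. One stereocentre and four carbons leave as a chiral-pool acid. The forward acylation must be faster than attack of the free alcohol of 27 on the neighbouring benzoate, and must avoid strong base.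

27 ⇒ 26 ⇒ 17 + 25. After the side-chain oxygen is put back under silicon, the C–O bond between C3 of unit B and the carboxylate oxygen of ring C is cut on the alkyl side. The carbonyl of 17 is shielded by two ortho groups, and activating it would invite attack by the side-chain oxygen; as a nucleophile the carboxylate has neither problem. The molecule falls into two halves of similar size. The forward step is an SN2 displacement with inversion, so 25 must carry the (S) carbinol, and displacement must outrun dehydration to the crotonate.

25 ⇒ 24 ⇒ 21 + 22. The C3–H bond of unit B is cut (carbinol back to ketone), then the acyl C–O bond of the acetoacetate. The (S) carbinol is not the chiral-pool series used elsewhere, and reduction of a β-keto ester under catalyst control needs no protecting group. Unit B then comes from an achiral four-carbon reagent in two steps. The demand is high enantiofacial control independent of the remote ring A centre, with benzyl ethers untouched.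

21 ⇒ 18 + 19. The aryl–CH2 bond is cut. The arene is symmetric and the carbinol is that of a commercial epoxide, so ring A costs one step. The nucleophile must attack only the CH2 terminus of 19.

17 ⇒ 16. The O–allyl bond is cut. A di-ortho-substituted benzoate cannot be saponified gently, whereas an allyl ester is cleaved at the alkyl–oxygen bond. The ester must survive the thermal key step.

16 ⇒ 10 + 13. Ring C bonds C3–C4 and C5–C6 are cut, and a CO2 bridge is restored between C3 and C6. The carboxyl, both flanking substituents and the stereocentre are then fixed on a heterocycle made by carbonyl chemistry, and the arene appears at the correct oxidation level. The tetrasubstituted arene reduces to an acyclic tricarbonyl problem. The demand is that a hindered, donor-substituted diene still reacts and that 13 survives the temperature.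

13 ⇒ 12 ⇒ 11. The C=C bond is cut by adding HBr back, then the two acetal C–O bonds by exchange. This leads to a commercial bromoacetal. The forward elimination must run cold and 13 must not be distilled.

10 ⇒ 9 ⇒ 8. The O–benzyl bond at pyrone C4 is cut, then the lactone bond O1–C2. This opens the ring to a tricarbonyl diester. The forward steps need O- rather than C-alkylation, and lactonization through the only six-membered mode.

8 ⇒ 6 + 7 ⇒ 3 ⇒ 2 ⇒ 1, and 6 ⇒ 4 + two molecules of 5. The C–C bond between the acyl carbonyl and the active methylene of 6 is cut, then the protecting and ester groups; both ester C–O bonds of 6 are cut back to the methyl esters. This reaches the chiral-pool hydroxy ester and a bulk keto diester. The forward steps need C-acylation without loss of the silyl ether and exchange of both ester groups.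

## Other disconnections considered

Alternative 1: The cut runs through ring A at C1–C2 and C3–C4 (C1 bears the chain) and leads to the enone A2 and the malonate A3. Forward, A3 would add to the β-carbon of A2 and the methyl ketone enolate would close onto one ester group to give the dione ester A1. Hydrolysis with decarboxylation, dehydrogenation to the resorcinol, O-benzylation and removal of the 4-methoxybenzyl group would then lead to 21.
- In its favour: bulk reagents, purely ionic and scalable chemistry, and a stereocentre from the same chiral pool.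
- Against it here: ring A is a symmetric resorcinol that step 11 delivers in one step. The ester of A1 must be removed, and turning a cyclohexane-1,3-dione into a resorcinol is a separate oxidation that usually needs forcing or halogenating conditions.
- On structure, it addresses the easy ring and leaves ring C untouched.
- On mechanism, it makes two bonds by enolate chemistry but arrives one oxidation level low, whereas the pyrone route reaches the arene by losing CO2 and an alcohol without an oxidant.
- On step economy, it needs about eight steps against one for 21.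
- It is the equal or the better of the chosen plan in reagent cost, in robustness on scale, and in having no thermally sensitive partner.
- The substitution pattern of A1 (ester between a carbonyl and the chain-bearing carbon) is in fact that of ring C. Applied there with the ester kept, it would rival the pyrone route in length, but the aromatization problem would remain.

Alternative 2: The cut removes both exocyclic C–C bonds of ring C (C1–carboxyl carbon and C6–CH2), leaving the aryne precursor A5 and the ketene silyl acetal A6. Forward, the aryne released from A5 by halogen–metal exchange would undergo [2+2] addition with A6 to give the benzocyclobutenone acetal A4. Cleavage of the bond between the acetal carbon and the ring CH would then give the benzoate A7, the methyl ester analogue of 16.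
- In its favour: the C3 benzyloxy group of the aryne directs the nucleophilic carbon to the remote aryne carbon, so the carboxyl carbon ends next to oxygen. Both ring C substituents arrive in one low-temperature step, the arene is bought with its benzyl ethers in place, and the carbinol centre comes from the same chiral-pool ester.
- Against it here: A5 needs several steps from a phloroglucinol-type precursor. Enolizing a β-silyloxy ester to make A6 risks β-elimination, and a strained intermediate must be opened in a further step. A7 is a di-ortho-substituted methyl benzoate that cannot be cleaved gently; an allyl ester is not an option because its ketene silyl acetal would undergo Ireland–Claisen rearrangement.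
- On structure, it attacks the same ring and the same two substituents as the chosen plan.
- On mechanism, it is a polar stepwise [2+2] followed by fragmentation, against a [4+2] and cycloreversion.
- On step economy, it is probably equal or shorter to a ring C ester, which is a point in its favour. A second point in its favour is that it needs no thermally labile ketene dibenzyl acetal.
- It is weaker on the ester handle required for the Mitsunobu coupling and on the availability of A5.

Alternative 3: The cut runs through ring A at C2–C3 and C4–C5 and leads to the cyclobutenone A9 and the siloxyalkyne A10. Forward, heating would open A9 to a vinylketene, which adds A10 in a [2+2] sense. Four-electron opening, six-electron closure and tautomerization would then give the mono-silylated resorcinol A8.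
- In its favour: neutral thermal conditions, complete regiocontrol, and two differentiated phenol oxygens.
- Against it here: ring A is symmetric, so differentiation buys nothing and both oxygens would still have to be converted to benzyl ethers. A9 and A10 each need a multi-step preparation, while 21 is one step from catalogue compounds.
- On structure, it solves a problem that ring A does not pose and cannot supply ring C, which needs a carboxyl.
- On mechanism, it is a cascade of four pericyclic events against two. Like the key step it reaches the arene without an oxidant, so the two are equal on that point.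
- A10 should tolerate heat better than 13, which is a point in its favour.
- On step economy, it is clearly worse for this target.

Key step: step 9

**Remarks on the chemistry**

- CIP analysis gives (R) for all four stereocentres of the target.
- The alcohol joined to the ring C acid is the C3 hydroxyl of unit B in the A–B hydroxy ester 25, not the ring A carbinol. Because the coupling inverts, unit B enters as the (S) carbinol while the ring A carbinol is (R) throughout.
- Benzyl ketene acetals are known to isomerize on strong heating by benzyl shifts. Compound 13 is therefore made below 50 °C, not distilled, used in excess, and the cycloaddition is held near 110 °C.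
- Step 3 takes up two molecules of 5 per molecule of 4, and step 7 two molecules of benzyl alcohol per molecule of 11.
- Compounds 11, 18, 19 and 22 are taken to be catalogue chemicals.

## Route

Step 1
Reactants: 1 methyl (R)-3-hydroxybutanoate
Product: 2 methyl (R)-3-(tert-butyldimethylsilyloxy)butanoate
Conditions: TBSCl, imidazole, DMF, 0 °C → rt
Reagents that add atoms: tert-butyldimethylsilyl chloride, CC(C)(C)[Si](C)(C)Cl
Why: Standard silylation of a secondary alcohol; the stereocentre is not touched and the silyl ether later serves as the side-chain protecting group of ring C and of unit D.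

Step 2
Reactants: 2 methyl (R)-3-(tert-butyldimethylsilyloxy)butanoate
Product: 3 (R)-3-(tert-butyldimethylsilyloxy)butanoic acid
Conditions: LiOH·H2O, THF/MeOH/H2O, 0 °C → rt; then 1 M HCl to pH 3, 0 °C
Reagents that add atoms: lithium hydroxide, [Li+].[OH-]
Why: Ester saponification; at or below room temperature the β-silyloxy group is too poor a leaving group for E1cB loss, and a brief cold acidification leaves the secondary silyl ether intact.

Step 3
Reactants: 4 dimethyl 3-oxopentanedioate; 5 allyl alcohol
Product: 6 diallyl 3-oxopentanedioate
Conditions: 5 (4 equiv), DMAP (cat.), toluene, reflux, 4 Å MS (MeOH removed)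
Reagents that add atoms: allyl alcohol (second equivalent), C=CCO
Why: Double transesterification of a β-keto ester, which exchanges far more readily than a simple ester; both ester groups are β to the ketone and each takes up one molecule of 5, and removal of methanol drives the exchange to the diallyl ester.

Step 4
Reactants: 3 (R)-3-(tert-butyldimethylsilyloxy)butanoic acid; 6 diallyl 3-oxopentanedioate
Product: 8 diallyl 2-[(R)-3-(tert-butyldimethylsilyloxy)butanoyl]-3-oxopentanedioate, via (R)-3-(tert-butyldimethylsilyloxy)butanoyl chloride 7 (not isolated)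
Conditions: (COCl)2, DMF (cat.), CH2Cl2, 0 °C → rt, concentrate; then 6, MgCl2, pyridine, CH2Cl2, 0 °C → rt; cold 1 M HCl work-up
Reagents that add atoms: none
Why: Magnesium-mediated soft-enolization C-acylation of a 1,3-dicarbonyl compound: the chelated enolate of 6 is acylated on carbon by 7, and the chelated tricarbonyl product resists a second acylation. The carbinol centre is β to the carbonyl and cannot epimerize; C2 of 8 is enolized and carries no defined configuration.

Step 5
Reactants: 8 diallyl 2-[(R)-3-(tert-butyldimethylsilyloxy)butanoyl]-3-oxopentanedioate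
Product: 9 allyl 4-hydroxy-6-[(R)-2-(tert-butyldimethylsilyloxy)propyl]-2-oxo-2H-pyran-5-carboxylate
Conditions: DBU (1.0 equiv), toluene, 80 °C; then aq. citric acid
Reagents that add atoms: none
Why: Lactonization of a tricarbonyl ester to a 4-hydroxy-2-pyrone: the enolate oxygen of the new acyl group attacks the remote allyl ester (6-exo-trig acyl substitution, the only six-membered mode) and the ring ketone enolizes. The delocalized anion is not basic enough to expel the silyloxy group.

Step 6
Reactants: 9 allyl 4-hydroxy-6-[(R)-2-(tert-butyldimethylsilyloxy)propyl]-2-oxo-2H-pyran-5-carboxylate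
Product: 10 allyl 4-(benzyloxy)-6-[(R)-2-(tert-butyldimethylsilyloxy)propyl]-2-oxo-2H-pyran-5-carboxylate
Conditions: BnOH, PPh3, diisopropyl azodicarboxylate, THF, 0 °C → rt
Reagents that add atoms: benzyl alcohol, OCc1ccccc1
Why: Mitsunobu O-alkylation of an acidic 4-hydroxy-2-pyrone, a reaction that alkylates the C4 oxygen and avoids the C3 benzylation that benzyl halides with carbonate bases can cause.

Step 7
Reactants: 11 2-bromo-1,1-diethoxyethane
Product: 12 2-bromo-1,1-bis(benzyloxy)ethane
Conditions: BnOH (2.2 equiv), TsOH·H2O (cat.), 90 °C, reduced pressure (EtOH removed)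
Reagents that add atoms: benzyl alcohol, OCc1ccccc1; benzyl alcohol (second equivalent), OCc1ccccc1
Why: Acid-catalysed acetal exchange in which both ethoxy groups are replaced by benzyl alcohol, driven by distilling out the more volatile ethanol.

Step 8
Reactants: 12 2-bromo-1,1-bis(benzyloxy)ethane
Product: 13 1,1-bis(benzyloxy)ethene
Conditions: KOtBu, THF, 0 → 45 °C; filtration through basic Al2O3; used at once
Reagents that add atoms: none
Why: E2 dehydrobromination of a bromoacetal, the classical entry to ketene acetals. Keeping the temperature low and omitting distillation avoid thermal benzyl shifts of the product.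

Step 9
Reactants: 10 allyl 4-(benzyloxy)-6-[(R)-2-(tert-butyldimethylsilyloxy)propyl]-2-oxo-2H-pyran-5-carboxylate; 13 1,1-bis(benzyloxy)ethene
Product: 16 allyl 2,4-bis(benzyloxy)-6-[(R)-2-(tert-butyldimethylsilyloxy)propyl]benzoate, via bridged bicyclic lactone 14 (not isolated), via cyclohexadiene ketal 15 (not isolated)
Conditions: 13 (3 equiv), toluene (1 M), BHT (cat.), 110 °C, sealed tube; then PPTS (cat.), 50 °C
Reagents that add atoms: none
Why: In an inverse-electron-demand Diels–Alder reaction the HOMO of 13 (largest at CH2) meets the LUMO of the diene C3=C4–C5=C6 of 10 (largest at C6, the β-carbon of the C5 acrylate), so that CH2–C6 bonding leads and bonding of the acetal carbon to C3 follows, giving lactone 14. Cycloreversion of 14 expels CO2 to give ketal 15, and 1,2-elimination of benzyl alcohol, completed by PPTS, gives arene 16. The closest known reaction type is the conversion of 2-pyrone-5-carboxylates and 3-carboxylates with ketene dialkyl acetals into alkoxybenzoates, applied here to a 4-alkoxy-6-alkyl member. Ring C is closed by an intermolecular [4+2] cycloaddition that forms arene bonds C3–C4 and C5–C6 and is followed by cycloreversion; no chain is cyclized, so no exo or endo mode of closure applies. No stereocentre is created in 16: the two bridgehead centres of 14 disappear with CO2 and the side-chain carbinol is a protected spectator. The step needs regioselectivity, CH2 to C6 and acetal carbon to C3, which the polarization by the C5 ester secures and which places the new oxygen para to the ester. It also needs loss of an alkoxy group only from the sp3 ketal carbon, which is assured because the other benzyloxy group sits on an sp2 carbon and both ketal oxygens are equivalent. The 4-benzyloxy and 6-alkyl groups slow the cycloaddition, hence the excess of 13, the high concentration and a temperature kept below that at which 13 is expected to undergo benzyl shifts.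

Step 10
Reactants: 16 allyl 2,4-bis(benzyloxy)-6-[(R)-2-(tert-butyldimethylsilyloxy)propyl]benzoate
Product: 17 2,4-bis(benzyloxy)-6-[(R)-2-(tert-butyldimethylsilyloxy)propyl]benzoic acid
Conditions: Pd(PPh3)4 (5 mol %), morpholine, THF, rt; aq. citric acid work-up
Reagents that add atoms: none
Why: Allyl ester cleavage by zerovalent palladium: ionization to a π-allyl complex breaks the alkyl–oxygen bond and morpholine traps the allyl group, so the hindered carbonyl is never attacked and the silyl and benzyl ethers are untouched.

Step 11
Reactants: 18 1,3-bis(benzyloxy)-5-bromobenzene; 19 (R)-2-methyloxirane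
Product: 21 (R)-1-[3,5-bis(benzyloxy)phenyl]propan-2-ol, via [3,5-bis(benzyloxy)phenyl]magnesium bromide 20 (not isolated)
Conditions: Mg, THF, reflux; then CuI (10 mol %), 19, −30 → 0 °C; aq. NH4Cl
Reagents that add atoms: none
Why: Grignard formation and copper-catalysed opening of the epoxide at its CH2 terminus; no bond to the stereocentre is broken, so the (R) configuration of 19 is carried into 21.

Step 12
Reactants: 21 (R)-1-[3,5-bis(benzyloxy)phenyl]propan-2-ol; 22 2,2,6-trimethyl-4H-1,3-dioxin-4-one
Product: 24 (R)-1-[3,5-bis(benzyloxy)phenyl]propan-2-yl 3-oxobutanoate, via acetylketene 23 (not isolated)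
Conditions: toluene, 110 °C (acetone distilled off)
Reagents that add atoms: none
Why: Thermal cycloreversion of the dioxinone releases acetylketene, which the secondary alcohol traps to give the acetoacetate under neutral conditions.

Step 13
Reactants: 24 (R)-1-[3,5-bis(benzyloxy)phenyl]propan-2-yl 3-oxobutanoate
Product: 25 (R)-1-[3,5-bis(benzyloxy)phenyl]propan-2-yl (S)-3-hydroxybutanoate
Conditions: H2 (10 atm), [RuCl(p-cymene)((S)-BINAP)]Cl (1 mol %), EtOH/CH2Cl2, 60 °C
Reagents that add atoms: none
Why: Noyori asymmetric hydrogenation of a β-keto ester: the chelated substrate is reduced on one face by the (S)-BINAP ruthenium hydride to the (S) carbinol, with catalyst control overriding the remote ring A centre. Aryl benzyl ethers are inert to this homogeneous catalyst.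

Step 14
Reactants: 17 2,4-bis(benzyloxy)-6-[(R)-2-(tert-butyldimethylsilyloxy)propyl]benzoic acid; 25 (R)-1-[3,5-bis(benzyloxy)phenyl]propan-2-yl (S)-3-hydroxybutanoate
Product: 26 (R)-4-{[(R)-1-(3,5-bis(benzyloxy)phenyl)propan-2-yl]oxy}-4-oxobutan-2-yl 2,4-bis(benzyloxy)-6-[(R)-2-(tert-butyldimethylsilyloxy)propyl]benzoate
Conditions: PPh3, diisopropyl azodicarboxylate (added last, slowly), toluene, 0 °C → rt
Reagents that add atoms: none
Why: Mitsunobu esterification: the carboxylate of 17 displaces the oxyphosphonium derived from 25 by SN2 with inversion, converting the (S) carbinol into the (R) ester. The hindered carbonyl is not attacked and the acid is never electrophilically activated, which rules out lactonization onto the side chain.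

Step 15
Reactants: 26 (R)-4-{[(R)-1-(3,5-bis(benzyloxy)phenyl)propan-2-yl]oxy}-4-oxobutan-2-yl 2,4-bis(benzyloxy)-6-[(R)-2-(tert-butyldimethylsilyloxy)propyl]benzoate
Product: 27 (R)-4-{[(R)-1-(3,5-bis(benzyloxy)phenyl)propan-2-yl]oxy}-4-oxobutan-2-yl 2,4-bis(benzyloxy)-6-[(R)-2-hydroxypropyl]benzoate
Conditions: HF·pyridine, pyridine, THF, 0 °C → rt
Reagents that add atoms: none
Why: Fluoride cleavage of a silyl ether in a buffered, mildly acidic medium. The absence of base protects the 3-aroyloxybutanoate from E1cB elimination and disfavours alkoxide-type attack of the new alcohol on the neighbouring benzoate.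

Step 16
Reactants: 27 (R)-4-{[(R)-1-(3,5-bis(benzyloxy)phenyl)propan-2-yl]oxy}-4-oxobutan-2-yl 2,4-bis(benzyloxy)-6-[(R)-2-hydroxypropyl]benzoate; 3 (R)-3-(tert-butyldimethylsilyloxy)butanoic acid
Product: 28 (R)-4-{[(R)-1-(3,5-bis(benzyloxy)phenyl)propan-2-yl]oxy}-4-oxobutan-2-yl 2,4-bis(benzyloxy)-6-[(R)-2-{[(R)-3-(tert-butyldimethylsilyloxy)butanoyl]oxy}propyl]benzoate
Conditions: DCC, DMAP (cat.), CH2Cl2, 0 °C → rt
Reagents that add atoms: none
Why: Steglich esterification of an unhindered secondary alcohol with an acid whose stereocentre is β to the carboxyl and so cannot epimerize; used directly after step 15 to keep the free alcohol short-lived.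

Step 17
Reactants: 28 (R)-4-{[(R)-1-(3,5-bis(benzyloxy)phenyl)propan-2-yl]oxy}-4-oxobutan-2-yl 2,4-bis(benzyloxy)-6-[(R)-2-{[(R)-3-(tert-butyldimethylsilyloxy)butanoyl]oxy}propyl]benzoate
Product: 29 (R)-4-{[(R)-1-(3,5-bis(benzyloxy)phenyl)propan-2-yl]oxy}-4-oxobutan-2-yl 2,4-bis(benzyloxy)-6-[(R)-2-{[(R)-3-hydroxybutanoyl]oxy}propyl]benzoate
Conditions: HF·pyridine, pyridine, THF, 0 °C → rt
Reagents that add atoms: none
Why: Buffered fluoride desilylation as in step 15; acidic conditions leave both 3-acyloxybutanoate esters and the new β-hydroxy ester intact.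

Step 18
Reactants: 29 (R)-4-{[(R)-1-(3,5-bis(benzyloxy)phenyl)propan-2-yl]oxy}-4-oxobutan-2-yl 2,4-bis(benzyloxy)-6-[(R)-2-{[(R)-3-hydroxybutanoyl]oxy}propyl]benzoate
Product: 30 hansforester J
Conditions: H2 (1 atm), 10% Pd/C, EtOAc/EtOH, rt
Reagents that add atoms: none
Why: Hydrogenolysis of four aryl benzyl ethers under neutral conditions; no ester oxygen is benzylic, so the three ester bonds and all four stereocentres are unaffected and toluene is the only by-product.

## Compound list

1 | methyl (R)-3-hydroxybutanoate | C[C@@H](O)CC(=O)OC | starting material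
2 | methyl (R)-3-(tert-butyldimethylsilyloxy)butanoate | C[C@@H](O[Si](C)(C)C(C)(C)C)CC(=O)OC | intermediate
3 | (R)-3-(tert-butyldimethylsilyloxy)butanoic acid | C[C@@H](O[Si](C)(C)C(C)(C)C)CC(=O)O | intermediate
4 | dimethyl 3-oxopentanedioate | COC(=O)CC(=O)CC(=O)OC | starting material
5 | allyl alcohol | C=CCO | starting material
6 | diallyl 3-oxopentanedioate | C=CCOC(=O)CC(=O)CC(=O)OCC=C | intermediate
7 | (R)-3-(tert-butyldimethylsilyloxy)butanoyl chloride | C[C@@H](O[Si](C)(C)C(C)(C)C)CC(=O)Cl | intermediate
8 | diallyl 2-[(R)-3-(tert-butyldimethylsilyloxy)butanoyl]-3-oxopentanedioate (C2 enolized, not a defined centre) | C=CCOC(=O)CC(=O)C(C(=O)OCC=C)C(=O)C[C@@H](C)O[Si](C)(C)C(C)(C)C | intermediate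
9 | allyl 4-hydroxy-6-[(R)-2-(tert-butyldimethylsilyloxy)propyl]-2-oxo-2H-pyran-5-carboxylate | C=CCOC(=O)C1=C(C[C@@H](C)O[Si](C)(C)C(C)(C)C)OC(=O)C=C1O | intermediate
10 | allyl 4-(benzyloxy)-6-[(R)-2-(tert-butyldimethylsilyloxy)propyl]-2-oxo-2H-pyran-5-carboxylate | C=CCOC(=O)C1=C(C[C@@H](C)O[Si](C)(C)C(C)(C)C)OC(=O)C=C1OCc1ccccc1 | intermediate
11 | 2-bromo-1,1-diethoxyethane | CCOC(CBr)OCC | starting material
12 | 2-bromo-1,1-bis(benzyloxy)ethane | BrCC(OCc1ccccc1)OCc1ccccc1 | intermediate
13 | 1,1-bis(benzyloxy)ethene (ketene dibenzyl acetal) | C=C(OCc1ccccc1)OCc1ccccc1 | intermediate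
14 | allyl 5,8,8-tris(benzyloxy)-3-oxo-1-[(R)-2-(tert-butyldimethylsilyloxy)propyl]-2-oxabicyclo[2.2.2]oct-5-ene-6-carboxylate (bridgeheads unassigned) | C=CCOC(=O)C1=C(OCc3ccccc3)C2C(=O)OC1(C[C@@H](C)O[Si](C)(C)C(C)(C)C)CC2(OCc4ccccc4)OCc5ccccc5 | intermediate
15 | allyl 4,4,6-tris(benzyloxy)-2-[(R)-2-(tert-butyldimethylsilyloxy)propyl]cyclohexa-1,5-diene-1-carboxylate | C=CCOC(=O)C1=C(C[C@@H](C)O[Si](C)(C)C(C)(C)C)CC(OCc2ccccc2)(OCc2ccccc2)C=C1OCc1ccccc1 | intermediate
16 | allyl 2,4-bis(benzyloxy)-6-[(R)-2-(tert-butyldimethylsilyloxy)propyl]benzoate | C=CCOC(=O)c1c(OCc2ccccc2)cc(OCc2ccccc2)cc1C[C@@H](C)O[Si](C)(C)C(C)(C)C | intermediate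
17 | 2,4-bis(benzyloxy)-6-[(R)-2-(tert-butyldimethylsilyloxy)propyl]benzoic acid | OC(=O)c1c(OCc2ccccc2)cc(OCc2ccccc2)cc1C[C@@H](C)O[Si](C)(C)C(C)(C)C | intermediate
18 | 1,3-bis(benzyloxy)-5-bromobenzene | Brc1cc(OCc2ccccc2)cc(OCc2ccccc2)c1 | starting material
19 | (R)-2-methyloxirane | C[C@@H]1CO1 | starting material
20 | [3,5-bis(benzyloxy)phenyl]magnesium bromide | Br[Mg]c1cc(OCc2ccccc2)cc(OCc2ccccc2)c1 | intermediate
21 | (R)-1-[3,5-bis(benzyloxy)phenyl]propan-2-ol | C[C@@H](O)Cc1cc(OCc2ccccc2)cc(OCc2ccccc2)c1 | intermediate
22 | 2,2,6-trimethyl-4H-1,3-dioxin-4-one | CC1=CC(=O)OC(C)(C)O1 | starting material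
23 | acetylketene | CC(=O)C=C=O | intermediate
24 | (R)-1-[3,5-bis(benzyloxy)phenyl]propan-2-yl 3-oxobutanoate | C[C@H](Cc1cc(OCc2ccccc2)cc(OCc2ccccc2)c1)OC(=O)CC(C)=O | intermediate
25 | (R)-1-[3,5-bis(benzyloxy)phenyl]propan-2-yl (S)-3-hydroxybutanoate | C[C@H](Cc1cc(OCc2ccccc2)cc(OCc2ccccc2)c1)OC(=O)C[C@H](C)O | intermediate
26 | (R)-4-{[(R)-1-(3,5-bis(benzyloxy)phenyl)propan-2-yl]oxy}-4-oxobutan-2-yl 2,4-bis(benzyloxy)-6-[(R)-2-(tert-butyldimethylsilyloxy)propyl]benzoate | C[C@H](Cc1cc(OCc2ccccc2)cc(OCc2ccccc2)c1)OC(=O)C[C@@H](C)OC(=O)c1c(OCc2ccccc2)cc(OCc2ccccc2)cc1C[C@@H](C)O[Si](C)(C)C(C)(C)C | intermediate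
27 | (R)-4-{[(R)-1-(3,5-bis(benzyloxy)phenyl)propan-2-yl]oxy}-4-oxobutan-2-yl 2,4-bis(benzyloxy)-6-[(R)-2-hydroxypropyl]benzoate | C[C@H](Cc1cc(OCc2ccccc2)cc(OCc2ccccc2)c1)OC(=O)C[C@@H](C)OC(=O)c1c(OCc2ccccc2)cc(OCc2ccccc2)cc1C[C@@H](C)O | intermediate
28 | (R)-4-{[(R)-1-(3,5-bis(benzyloxy)phenyl)propan-2-yl]oxy}-4-oxobutan-2-yl 2,4-bis(benzyloxy)-6-[(R)-2-{[(R)-3-(tert-butyldimethylsilyloxy)butanoyl]oxy}propyl]benzoate | C[C@H](Cc1cc(OCc2ccccc2)cc(OCc2ccccc2)c1)OC(=O)C[C@@H](C)OC(=O)c1c(OCc2ccccc2)cc(OCc2ccccc2)cc1C[C@@H](C)OC(=O)C[C@@H](C)O[Si](C)(C)C(C)(C)C | intermediate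
29 | (R)-4-{[(R)-1-(3,5-bis(benzyloxy)phenyl)propan-2-yl]oxy}-4-oxobutan-2-yl 2,4-bis(benzyloxy)-6-[(R)-2-{[(R)-3-hydroxybutanoyl]oxy}propyl]benzoate | C[C@H](Cc1cc(OCc2ccccc2)cc(OCc2ccccc2)c1)OC(=O)C[C@@H](C)OC(=O)c1c(OCc2ccccc2)cc(OCc2ccccc2)cc1C[C@@H](C)OC(=O)C[C@@H](C)O | intermediate
30 | hansforester J | C[C@H](Cc1cc(O)cc(O)c1)OC(=O)C[C@@H](C)OC(=O)c1c(O)cc(O)cc1C[C@@H](C)OC(=O)C[C@@H](C)O | target

## Step count and least certain steps

Total: 18 steps. Longest linear sequence: 12 steps from 1 (steps 1, 2, 4, 5, 6, 9, 10, 14, 15, 16, 17, 18).

**Step 9 (key step).** The cycloaddition may be too slow. The 4-benzyloxy group raises the diene LUMO and the 6-alkyl group hinders bonding at C6, so thermal isomerization or oligomerization of 13 may consume the dienophile first. The fallback sets out from 21 and returns at 17, attaching the carboxyl to a preformed arene. Silylation of 21 (TBSCl, imidazole, DMF) should give tert-butyl{[(R)-1-(3,5-bis(benzyloxy)phenyl)propan-2-yl]oxy}dimethylsilane F1. Bromination with NBS in MeCN at 0 °C, directed para to one benzyloxy group and ortho to the chain, should give tert-butyl{[(R)-1-(2-bromo-3,5-bis(benzyloxy)phenyl)propan-2-yl]oxy}dimethylsilane F2. Bromine–lithium exchange (n-BuLi, THF, −78 °C) and quenching with CO2 should then give 17 directly.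

**Step 8.** Elimination may be sluggish at the low temperature that the product requires, and 13 may be lost by hydrolysis, acid-induced oligomerization or benzyl shift during isolation. The fallback sets out from 12 and returns at 13 through a base-free syn-elimination. Displacement of bromide with PhSeNa (from (PhSe)2 and NaBH4, EtOH) should give [2,2-bis(benzyloxy)ethyl](phenyl)selane F3. Oxidation with NaIO4 (aq. MeOH, NaHCO3, 0 °C) should give [2,2-bis(benzyloxy)ethyl](phenyl)selane oxide F4. Warming F4 to about 70 °C with i-Pr2NH should release 13.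

**Step 14.** Dehydration of the activated 3-hydroxybutanoate to the crotonate may compete with displacement, because the carboxylate is hindered and only moderately acidic. The fallback sets out from 17 and returns at 26, using an alcohol that cannot eliminate to a conjugated ester. Mitsunobu coupling of 17 with (S)-pent-4-en-2-ol F5 should give (R)-pent-4-en-2-yl 2,4-bis(benzyloxy)-6-[(R)-2-(tert-butyldimethylsilyloxy)propyl]benzoate F6 with inversion. Ozonolysis (O3, CH2Cl2, −78 °C; Me2S) should give (R)-4-oxobutan-2-yl 2,4-bis(benzyloxy)-6-[(R)-2-(tert-butyldimethylsilyloxy)propyl]benzoate F7. Pinnick oxidation of crude F7 (NaClO2, NaH2PO4, 2-methylbut-2-ene) should give (R)-3-{[2,4-bis(benzyloxy)-6-((R)-2-(tert-butyldimethylsilyloxy)propyl)benzoyl]oxy}butanoic acid F8. Steglich esterification of F8 with 21 then gives 26; compounds 24 and 25 are no longer needed.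

**Step 15.** The liberated alcohol may transfer the aroyl group to itself, lactonizing onto the ring C ester and expelling the A–B alcohol. If the medium turns basic, the 3-aroyloxybutanoate may also eliminate. The fallback sets out from 16 and returns at 28. It frees and acylates the side-chain alcohol before the base-sensitive A–B ester is present, next to an allyl ester with a poorer leaving group. Desilylation of 16 (HF·pyridine) should give allyl 2,4-bis(benzyloxy)-6-[(R)-2-hydroxypropyl]benzoate F9. Acylation with 3 (DCC, DMAP) should give allyl 2,4-bis(benzyloxy)-6-[(R)-2-{[(R)-3-(tert-butyldimethylsilyloxy)butanoyl]oxy}propyl]benzoate F10. Deallylation (Pd(PPh3)4, morpholine) should give 2,4-bis(benzyloxy)-6-[(R)-2-{[(R)-3-(tert-butyldimethylsilyloxy)butanoyl]oxy}propyl]benzoic acid F11. Mitsunobu coupling of F11 with 25 then gives 28.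

**Step 13.** Facial selectivity may fall short, or the alcohol solvent may transesterify the keto ester, which would show up as a diastereomeric impurity or as loss of 21. The fallback sets out from 21 and returns at 25 using the chiral pool. Methyl (S)-3-hydroxybutanoate F12 is silylated (TBSCl, imidazole) to methyl (S)-3-(tert-butyldimethylsilyloxy)butanoate F13 and saponified (LiOH) to (S)-3-(tert-butyldimethylsilyloxy)butanoic acid F14. Steglich esterification of 21 with F14 should give (R)-1-[3,5-bis(benzyloxy)phenyl]propan-2-yl (S)-3-(tert-butyldimethylsilyloxy)butanoate F15. Desilylation with HF·pyridine then gives 25.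

## Further compounds

F1 | step 9 | tert-butyl{[(R)-1-(3,5-bis(benzyloxy)phenyl)propan-2-yl]oxy}dimethylsilane | C[C@H](Cc1cc(OCc2ccccc2)cc(OCc2ccccc2)c1)O[Si](C)(C)C(C)(C)C
F2 | step 9 | tert-butyl{[(R)-1-(2-bromo-3,5-bis(benzyloxy)phenyl)propan-2-yl]oxy}dimethylsilane | C[C@H](Cc1cc(OCc2ccccc2)cc(OCc2ccccc2)c1Br)O[Si](C)(C)C(C)(C)C
F3 | step 8 | [2,2-bis(benzyloxy)ethyl](phenyl)selane | C(OCc1ccccc1)(OCc1ccccc1)C[Se]c1ccccc1
F4 | step 8 | [2,2-bis(benzyloxy)ethyl](phenyl)selane oxide | O=[Se](CC(OCc1ccccc1)OCc1ccccc1)c1ccccc1
F5 | step 14 | (S)-pent-4-en-2-ol | C=CC[C@H](C)O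
F6 | step 14 | (R)-pent-4-en-2-yl 2,4-bis(benzyloxy)-6-[(R)-2-(tert-butyldimethylsilyloxy)propyl]benzoate | C=CC[C@@H](C)OC(=O)c1c(OCc2ccccc2)cc(OCc2ccccc2)cc1C[C@@H](C)O[Si](C)(C)C(C)(C)C
F7 | step 14 | (R)-4-oxobutan-2-yl 2,4-bis(benzyloxy)-6-[(R)-2-(tert-butyldimethylsilyloxy)propyl]benzoate | O=CC[C@@H](C)OC(=O)c1c(OCc2ccccc2)cc(OCc2ccccc2)cc1C[C@@H](C)O[Si](C)(C)C(C)(C)C
F8 | step 14 | (R)-3-{[2,4-bis(benzyloxy)-6-((R)-2-(tert-butyldimethylsilyloxy)propyl)benzoyl]oxy}butanoic acid | OC(=O)C[C@@H](C)OC(=O)c1c(OCc2ccccc2)cc(OCc2ccccc2)cc1C[C@@H](C)O[Si](C)(C)C(C)(C)C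
F9 | step 15 | allyl 2,4-bis(benzyloxy)-6-[(R)-2-hydroxypropyl]benzoate | C=CCOC(=O)c1c(OCc2ccccc2)cc(OCc2ccccc2)cc1C[C@@H](C)O
F10 | step 15 | allyl 2,4-bis(benzyloxy)-6-[(R)-2-{[(R)-3-(tert-butyldimethylsilyloxy)butanoyl]oxy}propyl]benzoate | C=CCOC(=O)c1c(OCc2ccccc2)cc(OCc2ccccc2)cc1C[C@@H](C)OC(=O)C[C@@H](C)O[Si](C)(C)C(C)(C)C
F11 | step 15 | 2,4-bis(benzyloxy)-6-[(R)-2-{[(R)-3-(tert-butyldimethylsilyloxy)butanoyl]oxy}propyl]benzoic acid | OC(=O)c1c(OCc2ccccc2)cc(OCc2ccccc2)cc1C[C@@H](C)OC(=O)C[C@@H](C)O[Si](C)(C)C(C)(C)C
F12 | step 13 | methyl (S)-3-hydroxybutanoate | C[C@H](O)CC(=O)OC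
F13 | step 13 | methyl (S)-3-(tert-butyldimethylsilyloxy)butanoate | C[C@H](O[Si](C)(C)C(C)(C)C)CC(=O)OC
F14 | step 13 | (S)-3-(tert-butyldimethylsilyloxy)butanoic acid | C[C@H](O[Si](C)(C)C(C)(C)C)CC(=O)O
F15 | step 13 | (R)-1-[3,5-bis(benzyloxy)phenyl]propan-2-yl (S)-3-(tert-butyldimethylsilyloxy)butanoate | C[C@H](Cc1cc(OCc2ccccc2)cc(OCc2ccccc2)c1)OC(=O)C[C@H](C)O[Si](C)(C)C(C)(C)C
A1 | alternative 1 | methyl 6-[(R)-2-(4-methoxybenzyloxy)propyl]-2,4-dioxocyclohexane-1-carboxylate | COC(=O)C1C(C[C@@H](C)OCc2ccc(OC)cc2)CC(=O)CC1=O
A2 | alternative 1 | (R,E)-6-(4-methoxybenzyloxy)hept-3-en-2-one | CC(=O)/C=C/C[C@@H](C)OCc1ccc(OC)cc1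
A3 | alternative 1 | dimethyl malonate | COC(=O)CC(=O)OC
A4 | alternative 2 | 4,6-bis(benzyloxy)benzocyclobutenone methyl trimethylsilyl acetal bearing the (R)-1-(tert-butyldimethylsilyloxy)ethyl group on the ring CH | C[C@@H](O[Si](C)(C)C(C)(C)C)C1c2cc(OCc3ccccc3)cc(OCc3ccccc3)c2C1(OC)O[Si](C)(C)C
A5 | alternative 2 | 3,5-bis(benzyloxy)-2-iodophenyl trifluoromethanesulfonate | FC(F)(F)S(=O)(=O)Oc1cc(OCc2ccccc2)cc(OCc2ccccc2)c1I
A6 | alternative 2 | (R)-tert-butyl{[4-methoxy-4-(trimethylsilyloxy)but-3-en-2-yl]oxy}dimethylsilane | C[C@@H](O[Si](C)(C)C(C)(C)C)C=C(OC)O[Si](C)(C)C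
A7 | alternative 2 | methyl 2,4-bis(benzyloxy)-6-[(R)-2-(tert-butyldimethylsilyloxy)propyl]benzoate | COC(=O)c1c(OCc2ccccc2)cc(OCc2ccccc2)cc1C[C@@H](C)O[Si](C)(C)C(C)(C)C
A8 | alternative 3 | 3-[(R)-2-(tert-butyldimethylsilyloxy)propyl]-5-(triisopropylsilyloxy)phenol | C[C@H](Cc1cc(O)cc(O[Si](C(C)C)(C(C)C)C(C)C)c1)O[Si](C)(C)C(C)(C)C
A9 | alternative 3 | 3-[(R)-2-(tert-butyldimethylsilyloxy)propyl]cyclobut-2-en-1-one | C[C@H](CC1=CC(=O)C1)O[Si](C)(C)C(C)(C)C
A10 | alternative 3 | (ethynyloxy)triisopropylsilane | C#CO[Si](C(C)C)(C(C)C)C(C)C
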